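By its uncatalysed step alone this substrate is slow: that step gives a half-life of 140 h, long against the run of 2.5 h.

substrate 0.050 M; acid 1.50 mM; time 2.5 h

    substrate → weak acid + target (k1 = 8.0 × 10⁻⁵ /min)
    2 substrate → homo dimer (k2 = 0.034 /M/min)
    weak acid ⇌ conjugate base + acid, settled at all times (K3 = 5.0 × 10⁻⁶ M)
    substrate + target → side product (k4 = 0.051 /M/min)
    substrate + acid → weak acid + acid + target (k5 = 6.0 /M/min)
    crystals ⇌ weak acid, rate k6*(cs6 - [weak acid]) while solid is left; crystals form when [weak acid] > cs6 (cs6 = 0.51 mM, k6 = 1.7 /min)

- acid is the free proton; pH is minus the decimal logarithm of its molar concentration
- a species is counted by the substrate in it: one homo dimer or side product counts as two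
- amounts and yields of weak acid count crystals too
- a doubled species enters its step squared and goes two at a time
- given per volume of solution although it is solid: crystals
- run time (flask): 2.5 h

* part of the substrate that has reacted at 2.5 h
* pH of the solution at 2.5 h

What sets the order of the rate? The acid-catalysed step gives its acid back, so at constant acid that step is pseudo-first-order in substrate, with coefficient 0.00900 /min, far above the uncatalysed 8.0 × 10⁻⁵ /min.

But does the acid stay constant, when weak acid dissociates? The charge of substrate far exceeds the solubility of weak acid, so I expect crystals to appear and to hold dissolved weak acid near 0.51 mM. Dissociation then adds about 1.70 × 10⁻⁶ M of acid, far less than the 1.50 mM charged, and I take the pH as 2.82.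

And the dimerisation, which is second order? At the start the acid-catalysed step uses substrate 2.6 times as fast as the dimerisation, so I keep the dimerisation in the reckoning. I count it as a first-order term at the charge, 0.00340 /min, which overstates it as substrate falls. The loss to side product starts from no target, and I leave it out, which understates the loss.

Your number, then? The sum is 0.0125 /min: the loss coefficient, the first-order rate of substrate loss with acid and substrate as charged. One exponential over the run gives 84.6 % reacted.

The forecast gives 81.6 % reacted and pH 2.823, holding that “Substrate then decays with a nearly constant first-order coefficient”. Its conversion is lower than mine.

The simulation gives 82.6 % reacted and pH 2.82. Read back from that conversion, the flask's average coefficient is 0.0117 /min, against the loss coefficient of 0.0125 /min, so my exponential lies 2.1 percentage points above the flask and the forecast 1.00 point below it. In the neighbouring flask, charged with 0.0037 M of acid and otherwise alike, the loss coefficient is 0.0257 /min, which gives 97.9 % reacted. That neighbour shows 97.6 %, with target at 82.5 % of the substrate charged, against 58.1 % in the first flask.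

(Its constants are assumed; the run is a simulation.)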